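The carboxyl carbon at C1 and the side chain at C5 are stripped back to carbonyls, which reveals that the cis-4a,8a-dimethyl decalin (ring A: C1–C4, C4a, C8a; ring B: C4a, C5–C8, C8a) is C2-symmetric about the midpoint of the C4a–C8a bond. Both angular methyls are therefore added in one flask across the C4a=C8a bond of the flat, achiral 2,3,4,6,7,8-hexahydronaphthalene-1,5-dione: a copper-catalysed asymmetric conjugate addition of Me3Al sets C8a and methylation of the resulting enolate sets C4a. A catalyst-controlled mono-reduction then turns one of the two homotopic carbonyls into a conformational lock that steers the C2 and C1 centres.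

Key step: step 2

Remark: the decalin carries the target numbering in every intermediate (C1 bears the future carboxyl carbon, C5 the future side chain), and CIP descriptors are attached to these locants.
Assumption: decahydronaphthalene-1,5-dione (cis/trans mixture) is bought; it is otherwise made from naphthalene-1,5-diol by hydrogenation and oxidation.
Remark: the enedione is reached by dehydrogenation of the saturated dione and not by dissolving-metal reduction of 1,5-dimethoxynaphthalene, because 1-methoxynaphthalenes tend to be protonated at the methoxy-bearing carbon and then lose methoxide.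
Assumption: the sense of induction of the ligand in step 2 is not known for this substrate; the antipode that gives (4aS,8aS)-7 is to be chosen after a trial with both.

Step 1
Reactants: 1 decahydronaphthalene-1,5-dione (cis/trans mixture)
Product: 3 2,3,4,6,7,8-hexahydronaphthalene-1,5-dione, via 8a-bromodecalin-1,5-dione 2 (not isolated)
Conditions: Br2 (1.0 equiv), AcOH, 20 °C; evaporation; then Et3N (2.5 equiv), CH2Cl2, 0 to 20 °C
Reagents that add atoms: none
Why: Acid-catalysed α-bromination should occur at the more substituted ring-fusion carbon C8a through the tetrasubstituted enol, and because this tertiary bromide lies β to the C5 carbonyl, Et3N removes HBr by an E1cB elimination across C4a–C8a to give the conjugated, achiral enedione.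

Step 2
Reactants: 3 2,3,4,6,7,8-hexahydronaphthalene-1,5-dione; 4 trimethylaluminium; 5 iodomethane
Product: 7 (4aS,8aS)-4a,8a-dimethyldecahydronaphthalene-1,5-dione, via dimethylaluminium enolate 6 (not isolated)
Conditions: Cu(OTf)2 (5 mol %), phosphoramidite [O,O'-1,1'-binaphthyl-2,2'-diyl N,N-bis(1-phenylethyl)phosphoramidite, unlike diastereomer with respect to axis and amine] (10 mol %, enantiomer giving 7), Me3Al (1.3 equiv), Et2O, −30 °C, 3 added over 2 h; then −78 °C, MeLi (1.2 equiv, less than total aluminium), DMPU, MeI (5 equiv), −78 to 0 °C; aqueous potassium sodium tartrate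
Reagents that add atoms: trimethylaluminium, C[Al](C)C; iodomethane, CI
Why: Proposed new method: Me3Al reduces Cu(OTf)2 to a monovalent methylcopper–phosphoramidite species that complexes the C4a=C8a bond, delivers methyl to C8a (β to the C5 carbonyl) by oxidative addition and reductive elimination and leaves the C4a=C5 dimethylaluminium enolate 6; MeLi, kept below the total aluminium so that it is consumed as the aluminate and not by the C1 ketone, raises the nucleophilicity of 6, which MeI then methylates on carbon at C4a. The closest known reaction type is the copper–phosphoramidite-catalysed conjugate addition of Me3Al to 3-substituted cyclohexenones that creates quaternary centres, with alkylation of the aluminium enolate after aluminate formation; new here is the tetrasubstituted ene-1,4-dione acceptor, whose second carbonyl compensates for the extra substituent. No ring is closed, because both rings are present in 3. C8a is set by the chiral ligand, which chooses one enantiotopic face of the flat enedione, and C4a by the substrate: MeI adds axially on ring B and anti to the pseudoaxial C8a–C1 bond, that is equatorially on ring A, which gives the cis-fused vicinal dimethyl pattern as in angular methylation of 1-decalone enolates and in conjugate additions to 10-methyloctalones. The two olefinic carbons of 3 are homotopic, so no regiochemistry arises, and the C2-symmetric product can be enriched by crystallisation. The selectivity needed is conjugate addition over electron-transfer reduction and 1,2-addition, secured by slow addition of 3 to an excess of the copper/aluminium reagent in Et2O at low temperature, and C- over O-methylation, secured by the soft electrophile MeI.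

Step 3
Reactants: 7 (4aS,8aS)-4a,8a-dimethyldecahydronaphthalene-1,5-dione
Product: 8 (4aS,5S,8aS)-5-hydroxy-4a,8a-dimethyloctahydronaphthalen-1(2H)-one
Conditions: (R)-2-methyl-CBS-oxazaborolidine [(R)-1-methyl-3,3-diphenyltetrahydro-1H,3H-pyrrolo[1,2-c][1,3,2]oxazaborole] (20 mol %), BH3·SMe2 (0.6 equiv), THF, −20 °C; MeOH quench; recovered 7 recycled
Reagents that add atoms: none
Why: In this Corey–Bakshi–Shibata reduction the two carbonyls of 7 are homotopic, so attack at either gives the same compound, the oxazaborolidine distinguishes the quaternary C4a side from the C6 methylene side and its (R)-enantiomer should deliver hydride to the face that gives the (5S)-alcohol with the hydroxyl cis to the angular methyls, and a deficit of borane holds the reaction at the mono-alcohol.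

Step 4
Reactants: 8 (4aS,5S,8aS)-5-hydroxy-4a,8a-dimethyloctahydronaphthalen-1(2H)-one; 5 iodomethane
Product: 11 (2R,4aS,5S,8aS)-5-hydroxy-2,4a,8a-trimethyloctahydronaphthalen-1(2H)-one, via dilithium alkoxide enolate 9 (not isolated), via C2-epimeric methyl ketones 10 (not isolated)
Conditions: LiN(i-Pr)2 (2.2 equiv), THF, −78 °C; MeI (1.2 equiv), −78 to −20 °C; H2O work-up; then NaOMe (0.2 equiv), MeOH, 20 °C
Reagents that add atoms: iodomethane, CI
Why: Kinetic lithium enolate alkylation at C2, the only enolisable position of the C1 ketone (the lithium alkoxide is inert to MeI at low temperature), is followed by base epimerisation in which the equatorial C5 hydroxyl locks the chair with the C8a methyl axial on ring A, where only the (2R) epimer with methyl trans to the angular methyls is equatorial while the (2S) epimer must accept a syn-axial methyl/methyl or hydroxyl/methyl contact.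

Step 5
Reactants: 11 (2R,4aS,5S,8aS)-5-hydroxy-2,4a,8a-trimethyloctahydronaphthalen-1(2H)-one; 12 methyltriphenylphosphonium bromide
Product: 14 (2R,4aS,5S,8aR)-2,4a,8a-trimethyl-1-methylidenedecahydronaphthalen-5-ol, via methylidenetriphenylphosphorane 13 (not isolated)
Conditions: 12 (4 equiv), KOt-Bu (4 equiv), toluene, 90 °C
Reagents that add atoms: methyltriphenylphosphonium bromide, C[P+](c1ccccc1)(c1ccccc1)c1ccccc1.[Br-]
Why: Wittig methylenation with the smallest ylide at elevated temperature is the established answer to a ketone flanked by a quaternary and a tertiary carbon, the basic medium cannot harm C2 because the (2R) epimer is the thermodynamic one, and no stereocenter is formed.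

Step 6
Reactants: 14 (2R,4aS,5S,8aR)-2,4a,8a-trimethyl-1-methylidenedecahydronaphthalen-5-ol
Product: 16 (2R,4aS,5S,8aR)-1-(hydroxymethyl)-2,4a,8a-trimethyldecahydronaphthalen-5-ol (C1 epimers), via alkylborane 15 (not isolated)
Conditions: BH3·THF (3 equiv), THF, 0 to 20 °C; then NaOH, H2O2, H2O, 0 to 40 °C
Reagents that add atoms: hydrogen peroxide, OO
Why: Anti-Markovnikov hydroboration of the 1,1-disubstituted alkene places boron on the unhindered terminal carbon and alkaline peroxide oxidation gives the primary alcohol, while the C1 configuration is left uncontrolled on purpose because step 7 corrects it.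

Step 7
Reactants: 16 (2R,4aS,5S,8aR)-1-(hydroxymethyl)-2,4a,8a-trimethyldecahydronaphthalen-5-ol (C1 epimers)
Product: 18 (1S,2R,4aS,5S,8aR)-5-hydroxy-2,4a,8a-trimethyldecahydronaphthalene-1-carbaldehyde, via C1-epimeric aldehydes 17 (not isolated)
Conditions: TEMPO (10 mol %), PhI(OAc)2 (1.2 equiv), CH2Cl2, 20 °C; aqueous NaHCO3 wash; then DBU (1 equiv), CH2Cl2, 20 °C
Reagents that add atoms: none
Why: Oxoammonium (TEMPO) oxidation is selective for the primary over the neopentyl secondary alcohol, and base epimerisation through the enol sets C1 under thermodynamic control, since with C2 fixed only the (1S) epimer holds the formyl group equatorial and trans to the C2 methyl whereas the (1R) epimer would press it axially against C5.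

Step 8
Reactants: 18 (1S,2R,4aS,5S,8aR)-5-hydroxy-2,4a,8a-trimethyldecahydronaphthalene-1-carbaldehyde
Product: 19 (1S,2R,4aS,8aR)-2,4a,8a-trimethyl-5-oxodecahydronaphthalene-1-carboxylic acid
Conditions: CrO3, H2SO4, H2O, acetone, 0 °C
Reagents that add atoms: water, O
Why: Jones oxidation converts the aldehyde through its hydrate into the carboxylic acid and the secondary alcohol into the ketone in one operation, the molecule has no alkene or acid-labile group at this stage, and the equatorial C1 centre is the stable epimer.

Step 9
Reactants: 19 (1S,2R,4aS,8aR)-2,4a,8a-trimethyl-5-oxodecahydronaphthalene-1-carboxylic acid; 20 (R)-solketal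
Product: 21 [(4S)-2,2-dimethyl-1,3-dioxolan-4-yl]methyl (1S,2R,4aS,8aR)-2,4a,8a-trimethyl-5-oxodecahydronaphthalene-1-carboxylate
Conditions: 20 (1.5 equiv), PPh3, DIAD, THF, 0 to 20 °C
Reagents that add atoms: (R)-solketal, CC1(C)OC[C@H](O1)CO
Why: Mitsunobu esterification activates the primary alcohol of 20 instead of the hindered carboxyl group, so the carboxylate attacks an unhindered CH2 carbon by SN2 displacement and the dioxolane stereocenter is untouched (its descriptor becomes S only through the priority change).

Step 10
Reactants: 21 [(4S)-2,2-dimethyl-1,3-dioxolan-4-yl]methyl (1S,2R,4aS,8aR)-2,4a,8a-trimethyl-5-oxodecahydronaphthalene-1-carboxylate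
Product: 23 [(4S)-2,2-dimethyl-1,3-dioxolan-4-yl]methyl (1S,2R,4aS,8aR)-2,4a,8a-trimethyl-5-(trifluoromethylsulfonyloxy)-1,2,3,4,4a,7,8,8a-octahydronaphthalene-1-carboxylate, via potassium enolate 22 (not isolated)
Conditions: KN(SiMe3)2 (1.2 equiv), THF, −78 °C; PhNTf2 (1.3 equiv), −78 to 0 °C
Reagents that add atoms: N-phenylbis(trifluoromethanesulfonimide), O=S(=O)(N(c1ccccc1)S(=O)(=O)C(F)(F)F)C(F)(F)F
Why: Kinetic deprotonation at C6, the only α-position of the ketone and far more acidic than the hindered C1–H of the ester, followed by O-sulfonylation of the enolate gives the C5=C6 enol triflate regiospecifically, and the equatorial ester cannot reach C6 for a Claisen-type closure.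

Step 11
Reactants: 23 the C5 enol triflate; 24 5-bromo-2-methylpent-2-ene
Product: 26 [(4S)-2,2-dimethyl-1,3-dioxolan-4-yl]methyl (1S,2R,4aR,8aR)-2,4a,8a-trimethyl-5-(4-methylpent-3-en-1-yl)-1,2,3,4,4a,7,8,8a-octahydronaphthalene-1-carboxylate, via homoprenylzinc bromide 25 (not isolated)
Conditions: 24 (2 equiv), Zn dust, LiCl, THF, 50 °C; then 23, Pd(dppf)Cl2 [dichloro(1,1'-bis(diphenylphosphino)ferrocene)palladium] (5 mol %), THF, 50 °C
Reagents that add atoms: 5-bromo-2-methylpent-2-ene, CC(C)=CCCBr
Why: In this Negishi coupling LiCl-assisted zinc insertion gives a primary alkylzinc that tolerates ester and acetal, and the bidentate dppf ligand on palladium favours reductive elimination over β-hydride elimination, so the C5–C(sp3) bond forms with the ring alkene fixed at C5=C6 and no stereocenter affected.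

Step 12
Reactants: 26 the coupled acetonide ester
Product: 27 (2S)-2,3-dihydroxypropyl (1S,2R,4aR,8aR)-2,4a,8a-trimethyl-5-(4-methylpent-3-en-1-yl)-1,2,3,4,4a,7,8,8a-octahydronaphthalene-1-carboxylate
Conditions: AcOH/H2O 4:1, 40 °C
Reagents that add atoms: none
Why: Mild acid hydrolysis of the isopropylidene acetal leaves the trisubstituted alkenes intact, and migration of the hindered acyl group is slow, so the glycerol stereocenter and the ester position are retained.

Step 13
Reactants: 27 the monoacylglycerol diol; 28 acetyl chloride
Product: 29 (2S)-3-acetoxy-2-hydroxypropyl (1S,2R,4aR,8aR)-2,4a,8a-trimethyl-5-(4-methylpent-3-en-1-yl)-1,2,3,4,4a,7,8,8a-octahydronaphthalene-1-carboxylate (CNP0146255.1)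
Conditions: AcCl (1.05 equiv), 2,4,6-collidine, CH2Cl2, −78 °C
Reagents that add atoms: acetyl chloride, CC(Cl)=O
Why: Low-temperature acylation with one equivalent of acetyl chloride and a hindered pyridine base is selective for the primary over the secondary hydroxyl, which should give the target without touching any stereocenter.

Compound list
1 | decahydronaphthalene-1,5-dione (cis/trans mixture) | O=C1CCCC2C1CCCC2=O | starting material
2 | 8a-bromodecahydronaphthalene-1,5-dione | O=C1CCCC2C(=O)CCCC12Br | intermediate
3 | 2,3,4,6,7,8-hexahydronaphthalene-1,5-dione (achiral enedione) | O=C1CCCC2=C1CCCC2=O | intermediate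
4 | trimethylaluminium | C[Al](C)C | starting material
5 | iodomethane | CI | starting material
6 | (8aS)-5-(dimethylalumanyloxy)-8a-methyl-3,4,6,7,8,8a-hexahydronaphthalen-1(2H)-one (aluminium enolate) | O=C1CCCC2=C(O[Al](C)C)CCC[C@]12C | intermediate
7 | (4aS,8aS)-4a,8a-dimethyldecahydronaphthalene-1,5-dione (cis ring fusion, C2-symmetric) | O=C1CCC[C@]2(C)C(=O)CCC[C@]12C | intermediate
8 | (4aS,5S,8aS)-5-hydroxy-4a,8a-dimethyloctahydronaphthalen-1(2H)-one (hydroxyl cis to the angular methyls) | O=C1CCC[C@]2(C)[C@@H](O)CCC[C@]12C | intermediate
9 | dilithium alkoxide enolate of 8 (C1=C2 enolate) | [Li]OC1=CCC[C@]2(C)[C@@H](O[Li])CCC[C@]12C | intermediate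
10 | (4aS,5S,8aS)-5-hydroxy-2,4a,8a-trimethyloctahydronaphthalen-1(2H)-one, mixture of C2 epimers | O=C1C(C)CC[C@]2(C)[C@@H](O)CCC[C@]12C | intermediate
11 | (2R,4aS,5S,8aS)-5-hydroxy-2,4a,8a-trimethyloctahydronaphthalen-1(2H)-one (C2 methyl trans to the angular methyls) | O=C1[C@H](C)CC[C@]2(C)[C@@H](O)CCC[C@]12C | intermediate
12 | methyltriphenylphosphonium bromide | C[P+](c1ccccc1)(c1ccccc1)c1ccccc1.[Br-] | starting material
13 | methylidenetriphenylphosphorane | C=P(c1ccccc1)(c1ccccc1)c1ccccc1 | intermediate
14 | (2R,4aS,5S,8aR)-2,4a,8a-trimethyl-1-methylidenedecahydronaphthalen-5-ol | C=C1[C@H](C)CC[C@]2(C)[C@@H](O)CCC[C@]12C | intermediate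
15 | C1-(borylmethyl) C5-O-boryl intermediate, C1 epimers, drawn as the monoalkylborane | [BH2]CC1[C@H](C)CC[C@]2(C)[C@@H](O[BH2])CCC[C@]12C | intermediate
16 | (2R,4aS,5S,8aR)-1-(hydroxymethyl)-2,4a,8a-trimethyldecahydronaphthalen-5-ol, C1 epimers | OCC1[C@H](C)CC[C@]2(C)[C@@H](O)CCC[C@]12C | intermediate
17 | (2R,4aS,5S,8aR)-5-hydroxy-2,4a,8a-trimethyldecahydronaphthalene-1-carbaldehyde, C1 epimers | O=CC1[C@H](C)CC[C@]2(C)[C@@H](O)CCC[C@]12C | intermediate
18 | (1S,2R,4aS,5S,8aR)-5-hydroxy-2,4a,8a-trimethyldecahydronaphthalene-1-carbaldehyde (formyl cis to the angular methyls, trans to the C2 methyl) | O=C[C@H]1[C@H](C)CC[C@]2(C)[C@@H](O)CCC[C@]12C | intermediate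
19 | (1S,2R,4aS,8aR)-2,4a,8a-trimethyl-5-oxodecahydronaphthalene-1-carboxylic acid | OC(=O)[C@H]1[C@H](C)CC[C@]2(C)C(=O)CCC[C@]12C | intermediate
20 | (R)-solketal, (R)-(2,2-dimethyl-1,3-dioxolan-4-yl)methanol | CC1(C)OC[C@H](O1)CO | starting material
21 | [(4S)-2,2-dimethyl-1,3-dioxolan-4-yl]methyl (1S,2R,4aS,8aR)-2,4a,8a-trimethyl-5-oxodecahydronaphthalene-1-carboxylate | CC1(C)OC[C@H](O1)COC(=O)[C@H]2[C@H](C)CC[C@]3(C)C(=O)CCC[C@]23C | intermediate
22 | potassium C5=C6 enolate of 21 | CC1(C)OC[C@H](O1)COC(=O)[C@H]2[C@H](C)CC[C@]3(C)C(O[K])=CCC[C@]23C | intermediate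
23 | [(4S)-2,2-dimethyl-1,3-dioxolan-4-yl]methyl (1S,2R,4aS,8aR)-2,4a,8a-trimethyl-5-(trifluoromethylsulfonyloxy)-1,2,3,4,4a,7,8,8a-octahydronaphthalene-1-carboxylate | CC1(C)OC[C@H](O1)COC(=O)[C@H]2[C@H](C)CC[C@]3(C)C(OS(=O)(=O)C(F)(F)F)=CCC[C@]23C | intermediate
24 | 5-bromo-2-methylpent-2-ene | CC(C)=CCCBr | starting material
25 | (4-methylpent-3-en-1-yl)zinc bromide | CC(C)=CCC[Zn]Br | intermediate
26 | [(4S)-2,2-dimethyl-1,3-dioxolan-4-yl]methyl (1S,2R,4aR,8aR)-2,4a,8a-trimethyl-5-(4-methylpent-3-en-1-yl)-1,2,3,4,4a,7,8,8a-octahydronaphthalene-1-carboxylate | CC1(C)OC[C@H](O1)COC(=O)[C@H]2[C@H](C)CC[C@]3(C)C(CCC=C(C)C)=CCC[C@]23C | intermediate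
27 | (2S)-2,3-dihydroxypropyl (1S,2R,4aR,8aR)-2,4a,8a-trimethyl-5-(4-methylpent-3-en-1-yl)-1,2,3,4,4a,7,8,8a-octahydronaphthalene-1-carboxylate | OC[C@H](O)COC(=O)[C@H]1[C@H](C)CC[C@]2(C)C(CCC=C(C)C)=CCC[C@]12C | intermediate
28 | acetyl chloride | CC(Cl)=O | starting material
29 | (2S)-3-acetoxy-2-hydroxypropyl (1S,2R,4aR,8aR)-2,4a,8a-trimethyl-5-(4-methylpent-3-en-1-yl)-1,2,3,4,4a,7,8,8a-octahydronaphthalene-1-carboxylate | CC(=O)OC[C@H](O)COC(=O)[C@H]1[C@H](C)CC[C@]2(C)C(CCC=C(C)C)=CCC[C@]12C | target

Total step count: 13. Longest linear sequence: 13 steps (1 to 29); the reagents 4, 5, 12, 20, 24 and 28 are bought.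

Steps most likely to fail

Step 2 carries the label and the main risk. Three processes may go wrong: poor discrimination of the enantiotopic faces of 3, electron-transfer reduction of the enedione in place of methyl transfer, and O-methylation or trans-alkylation of the crowded C4a enolate. The fallback uses known chemistry and sets out from 3. Conjugate addition of lithium dimethylcuprate (Me2CuLi from MeLi and CuI, Et2O, −78 °C) with trapping of the lithium enolate by MeI/HMPA, the classical cuprate addition–enolate alkylation, should give racemic cis-4a,8a-dimethyldecahydronaphthalene-1,5-dione F1. Under the conditions of step 3 the (R)-oxazaborolidine should reduce both enantiomers to (5S)-carbinols, so the (4aS,8aS) half becomes 8 and the (4aR,8aR) half becomes the diastereomer (4aR,5S,8aR)-5-hydroxy-4a,8a-dimethyloctahydronaphthalen-1(2H)-one F2. F2 is removed by chromatography and the route is rejoined at 8.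

Step 3 may suffer from incomplete catalyst control at a carbonyl that is neopentyl on one side, and from over-reduction to the diol. Its outcome matters because the hydroxyl configuration decides the sense of the C2 and C1 centres. The fallback sets out from 7 and gives up catalyst control. Substrate-controlled reduction with a deficit of NaBH4 (MeOH, −20 °C) should give 8 together with its C5 epimer (4aS,5R,8aS)-5-hydroxy-4a,8a-dimethyloctahydronaphthalen-1(2H)-one F3. The two are separated by chromatography and assigned by NOE to the angular methyls; F3 and any diol are oxidised back to 7 with Dess–Martin periodinane and resubmitted. The route is rejoined at 8.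

Step 5 may fail through steric shielding of the C1 carbonyl, with enolisation taking the place of addition of the phosphorus ylide. The fallback sets out from 11 and avoids olefination and hydroboration altogether. Corey–Chaykovsky epoxidation with the smaller dimethylsulfonium methylide (Me3S+ I−, n-BuLi, THF, 0 °C) should give the spiro-epoxide (2R,4aS,5S,8aS)-2,4a,8a-trimethylspiro[decahydronaphthalene-1,2'-oxiran]-5-ol F4. Meinwald rearrangement with BF3·OEt2 (CH2Cl2, −78 °C) should then give the aldehyde mixture 17 by hydride shift, and DBU equilibrates it to 18. This replaces steps 5 to 7, and the route is rejoined at 18.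

Further compounds
F1 | step 2 | racemic cis-4a,8a-dimethyldecahydronaphthalene-1,5-dione (7 plus its (4aR,8aR) enantiomer, which is drawn) | O=C1CCC[C@@]2(C)C(=O)CCC[C@@]12C
F2 | step 2 | (4aR,5S,8aR)-5-hydroxy-4a,8a-dimethyloctahydronaphthalen-1(2H)-one | O=C1CCC[C@@]2(C)[C@@H](O)CCC[C@@]12C
F3 | step 3 | (4aS,5R,8aS)-5-hydroxy-4a,8a-dimethyloctahydronaphthalen-1(2H)-one | O=C1CCC[C@]2(C)[C@H](O)CCC[C@]12C
F4 | step 5 | (2R,4aS,5S,8aS)-2,4a,8a-trimethylspiro[decahydronaphthalene-1,2'-oxiran]-5-ol (spiro carbon not defined) | O1CC12[C@H](C)CC[C@]3(C)[C@@H](O)CCC[C@]23C
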